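Slowness was what I looked for first: Monday's flask went from 55 °C to 25 °C at 1.0 h and then stood cooled for 20.0 min, so I asked how slowly its ring might fall towards a colder level.

the same everywhere: starting material 0.20 M

| charge | solid activator | temperature | remark | time |
|---|---|---|---|---|
| south-east | 0.22 M | 20 °C | run made earlier |  |
| south | 0.35 M | 40 °C | run made earlier |  |
| Monday's | 0.160 M |  | at 55 °C until 1.0 h, from then on at 25 °C | 80 min |
| Thursday's | 0.160 M | 55 °C |  | 80 min |
| Wednesday's | 0.160 M | 40 °C |  | 80 min |
| Saturday's | 0.160 M | 25 °C |  | 80 min |

- south-east (time / min: ring / %): 50.0: 11.0; 120: 11.9; 240: 9.0; 480: 9.3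
- south (time / min: ring / %): 50.0: 23.6; 120: 24.2; 180: 22.9

(readings scatter by 0.5 percentage points)

* the flask with the highest amount of ring, in percent of the starting material charged ("all alike" if they lie within 1.5 percentage points) (Monday's / Thursday's / Wednesday's / Saturday's / all alike)
* final ring, as a percentage of the starting material charged, in Monday's
* final ring, as a percentage of the starting material charged, in Thursday's
* final ring, as a percentage of the starting material charged, in Wednesday's
* final ring, as a percentage of the starting material charged, in Saturday's

- at the start none of the solid activator is in solution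

My reckoning for Monday's was the cold level plus the gap between the hot and cold levels, times exp(−window/lifetime). I took each number in turn. In the south-east run, ring fell from 11.5% in the first pair of readings to 9.15% in the last pair, a drop larger than the scatter, and the fall lay between 120 min and 240 min. I let 3 lifetimes fill that interval, which gave a sag lifetime (relaxation time) of 40.0 min, the time in which ring's distance from its lower level shrinks to 36.8% of itself. The window then kept 60.7% of the gap.

An error in the hot level passed into Monday's at that share, so a scatter-sized error moved my answer by 0.3 percentage points. But my levels, scaled from the mean reading 23.6% of the south run, came to 40.5% hot and 11.0% cold, and a lifetime of 20.0 min moved my answer by 7 points, more than the scatter. The lifetime was therefore the number to know well, and mine came from 20 °C. I reckoned 28.9% for Monday's.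

The forecast put Thursday's highest, with 38% there, 23% in Wednesday's, 13% in Saturday's and 34% in Monday's (range 20% to 43%), reasoning that “ring already formed probably persists”; my Monday's figure was lower.

The flasks gave 21.5% in Monday's, 33.6% in Thursday's, 19.7% in Wednesday's and 10.1% in Saturday's, with Thursday's highest.

    activated form → ring (k = 0.0400 min⁻¹, Ea = 80.0 kJ mol⁻¹)
    solid activator ⇌ activator, rate k2*(cs2 - [activator]) while solid is left; crystals form when [activator] > cs2 (solubility = 0.170 M, k = 0.720 min⁻¹)
    starting material + activated form → open dimer (k = 0.620 M⁻¹ min⁻¹, Ea = 53.0 kJ mol⁻¹)
    starting material + activator → activated form (k = 0.280 M⁻¹ min⁻¹, Ea = 69.0 kJ mol⁻¹)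
    ring ⇌ isomer of the product (K = 2.60, k = 0.0380 min⁻¹, Ea = 90.0 kJ mol⁻¹, ΔH = −38.0 kJ mol⁻¹)
    (constants at 25 °C)

At 25 °C ring and isomer of the product relax with a lifetime of 19.0 min, shorter than my 40.0 min, so the window of 20.0 min held 1.05 lifetimes rather than 0.500, and Monday's ring went from 33.3% at 60.0 min to 21.5% at 80.0 min, on its way to 15.4% at 800 min. Monday's, read at 2.5 h, had 4.74 of these lifetimes behind it, or 2.25 of mine, and its ring stood at 15.4%.

The data stem from a simulated flask for substances that don't exist; scatter was added.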